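(The readings were generated by integration with constants of no real substance; the scatter is artificial.)

In a closed flask where free catalyst turns substrate into target, the target made, reading less target charged, is the same with or without added target: at 0.40 h it is 19.5% of the charge in the alpha run and 20.0% in the theta run. Within the scatter, the two runs can therefore be averaged as shares of the charge.

| setting | alpha | theta | epsilon |
|---|---|---|---|
| substrate | 0.400 M | 0.400 M | 0.400 M |
| free catalyst | 0.00200 M | 0.00200 M | 0.00200 M |
| target |  | 0.200 M |  |
| time |  |  | 59 h |

| run | time / h | [target] / M |
|---|---|---|
| alpha run | 0.40 | 0.078 |
| alpha run | 0.68 | 0.109 |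
| alpha run | 1.2 | 0.127 |
| alpha run | 2.0 | 0.148 |
| alpha run | 3.4 | 0.157 |
| alpha run | 5.8 | 0.162 |
| alpha run | 9.9 | 0.168 |
| theta run | 0.40 | 0.280 |
| theta run | 0.68 | 0.311 |
| theta run | 1.2 | 0.319 |
| theta run | 2.0 | 0.341 |
| theta run | 3.4 | 0.349 |
| theta run | 5.8 | 0.359 |
| theta run | 9.9 | 0.351 |

(standard deviation of a reading: 0.006 M)

- target in the epsilon run at 59 h, as a share of the substrate charged

- Overall: substrate -> target, with free catalyst as catalyst.
- Constant volume, constant temperature.
- Bound and free are read together.

The bench rule treats the flask as first order. The alpha run's first reading gives a lifetime of 2.05 h, the time to make the whole charge at that opening pace, and the share made should be one minus the exponential of minus time over lifetime. At 0.68 h in the alpha run the rule says 28.2% and the reading is 27.2%. At 2.0 h it says 62.3% against a reading of 37.0%, so the border lies before that time, and the alpha run stands near 42.0% at 9.9 h.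

My own reckoning supposes that substrate goes by a second-order rate and target takes a fixed share of it. Integrated, the share still to come then falls inversely with time at late times. The averaged shares are 36.1% at 2.0 h and 39.9% at 9.9 h. These readings give the creep number 0.0940 h, the share still to come multiplied by the time. As a test, it gives 38.1% at 3.4 h, where the unused readings average 38.2%. At 59 h it gives 40.7%.

The forecast, 42.5%, stands above this and holds that “the catalyst must be dying on its own clock”.

The epsilon flask gives 40.8%.

    free catalyst + substrate ⇌ catalyst-substrate complex, settled at all times (2.800 /M)
    catalyst-substrate complex + substrate ⇌ doubly bound catalyst, settled at all times (2.200 /M)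
    doubly bound catalyst → target + catalyst-substrate complex (540.0 /h)
    2 substrate → homo dimer (2.711 /M/h)

Removing the loss of two substrate to homo dimer from the epsilon flask lifts target at 59 h from 40.8% to 99.3%, so that loss is the reason for the shortfall, accounting for 99% of what is missing. With the loss, the creep number 0.0940 h puts the target still to come after that time at an estimated 0.159% of the charge. Without it, the share short of the charge at 59 h, multiplied by that time, gives a larger creep number, of 0.394 h.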